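**Remark on the chemistry (numbering assumed throughout):** the ring is numbered as in quinic acid. C1 is the quaternary carbon and C7 its carboxyl carbon; C3 and C4 carry the two free, mutually cis hydroxyls; C5 carries the caffeoyl ester, with O5 trans to O4.

## Analysis of the target

The target is a single cyclohexane ring with the quinic acid skeleton. C1 is fully substituted (OCH3, the C7 carboxyl, C2, C6), C2 and C6 are methylenes, and C3, C4 and C5 are contiguous carbinol carbons, O5 being esterified with (E)‑caffeic acid. There are four stereocentres: O1 is cis to O3 and O4, C7 is cis to O5, O3/O4 are cis and O4/O5 trans, so that O3 and O5 are trans across the ring. In the chair, O1 and O3 are 1,3‑diaxial. The sensitive groups are the catechol (oxidised readily, above all in base), the cinnamate C=C bond (no hydrogenation once it is present) and the O5 ester next to the free O4–H (acyl migration and hydrolysis in base). The synthesis is hard for three reasons. The tertiary methyl ether sits on a quaternary carbon next to a carboxyl group. Only O5 of three secondary hydroxyls may be acylated. The endgame is restricted to acidic, non‑reductive deprotection. The strategy rests on one feature: when C1 is a carbonyl carbon, the trans C3/C5 pair (both R) gives C4 two identical ring arms, so C4 is not stereogenic and the ketone has only two stereocentres. These two centres map directly onto C2 and C4 of D‑arabinitol, and a single facial choice in an addition to C1 then defines C1 and C4 together.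

## Retrosynthetic reasoning

**Target 21 from the protected ester 20.** The caffeoyl ester tolerates neither hydrogenolysis nor base, so every group still present at the end must fall in acid. In 20 these are the O3/O4 acetonide, the tert‑butyl ester at C7 and the two aryl acetates. No skeletal bond is cut; the gain is a single final operation that leaves the O5 ester and the E‑alkene alone.

**Ester 20 from alcohol 16 and acid chloride 19.** The O5–acyl bond is cut because it joins the two halves of the molecule and brings in the oxidation‑ and reduction‑sensitive cinnamoyl unit as late as possible. The forward reaction only has to acylate the one free hydroxyl of 16. Compound 19 comes from caffeic acid 17 through its diacetate 18.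

**Alcohol 16 from triol 15, tribenzyl ester 14 and acid 13.** O5 must be the only free hydroxyl in 16, and the target's own stereochemistry provides the means. The cis O3/O4 pair can close a five‑membered cyclic acetal, whereas the trans O4/O5 pair cannot do so without strain. Triol 15 comes from 14 by hydrogenolysis, which is allowed because no alkene is present yet. The tert‑butyl ester, made from acid 13, is needed because C7 is cis to O5. A free acid or a small ester could close onto O5 as a bridged lactone and consume the hydroxyl that must be acylated.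

**Acid 13 from furan 12.** C7 is traced back to the furan carbon attached to C1; oxidative cleavage of both furan double bonds leaves that carbon as the carboxyl group. Benzyl ethers are the spectators because they survive the organometallic step and the methylation, and leave by hydrogenolysis before the cinnamate arrives.

**Furan 12 from ketone 8 and furan 9 (as 2‑lithiofuran 10).** The C1–C7 and O1–CH3 bonds are cut together. This removes the quaternary centre and leaves ketone 8, which has two stereocentres and a non‑stereogenic C4. The forward reaction must bring 10 to the face of the carbonyl that carries O5, so that O1 ends up cis to O3 and O4, and must then methylate the hindered alkoxide 11 before work‑up.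

**Ketone 8 from the geminal isocyano sulfone 7, and 7 from diiodide 5 and TosMIC 6.** The C1–C2 and C1–C6 bonds are cut. C1 is supplied by 6 as a carbonyl dianion equivalent, and 5 is the matching 1,5‑dielectrophile. The forward reaction is a double alkylation that closes the six‑membered ring, followed by hydrolytic unmasking of the carbonyl group.

**Diiodide 5 from diol 4, and 4 from 3, 2 and D‑arabinitol 1.** C2 and C4 of 1 become C3 and C5 of 8 without any bond to them being broken. Only protecting‑group work is needed: trityl ethers on the two primary hydroxyls, benzyl ethers on the three secondary ones, detritylation, and replacement of the primary hydroxyls by iodide.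

## Alternatives that were turned down

**Alternative 1:** The C1–O1 bond is formed by epoxidation of an exocyclic C1=C7 alkene, the methylenecyclohexane A1, whose free axial C3 hydroxyl delivers a vanadium‑bound peroxide to its own face. The product is the spiro‑epoxide A2, with O1 cis to O3.

- **For:** a bound directing group selects the face, and O3 stands in exactly the 1,3‑diaxial relation to O1 that the target shows. On facial control alone this alternative is at least as strong as the chosen route, which relies on a conformational bias.
- **Against:** A1 would itself come from a C1 ketone of the type of 8 by methylenation, so the route is the chosen one with more steps added. In A2, C7 is only at the alcohol oxidation level. The epoxide must be opened at C7, the primary carbinol oxidised twice, and the most hindered hydroxyl of a polyol methylated selectively, each with its own protecting‑group changes. The directing hydroxyl must be O3, so the trans O4/O5 pair has to be masked. In A1 and A2 this is a strained trans‑fused acetonide, which would not form in preference to the cis O3/O4 acetonide. Homoallylic direction to a 1,1‑disubstituted alkene is also weaker than the allylic case.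
- **Comparison:** the chosen route makes C1–C7 at the carboxyl oxidation level and O1–CH3 in one flask from the same kind of ketone. That is five or six fewer operations, paid for with less secure facial control.

**Alternative 2:** The C1–C6 and C2–C3 bonds are cut in a [4+2] sense. Buta‑1,3‑diene A3 and methyl 2‑methoxyacrylate A4 combine under a chiral cationic oxazaborolidine Lewis acid to give the cyclohexene ester A5 with C1 set. C3, C4 and C5 would then be relayed from C1 by lactonisation onto the alkene, elimination and dihydroxylation.

- **For:** one step from two simple compounds to the carbocycle, catalytic asymmetry, and the methyl ether and carboxyl are in place from the start. Up to the ring this is clearly shorter than the six steps to 8, and it avoids methylating a hindered alkoxide.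
- **Against:** A4 is a captodative, weakly electrophilic dienophile and A3 is the least reactive diene. The alkoxy oxygen offers the Lewis acid a second binding site, so both rate and enantioselectivity are open questions for this pair. Any shortfall in enantiomeric purity at C1 is carried into all later centres of a target that must be a single enantiomer. After A5, three stereocentres still have to be made in about eight further operations, and the lactone that relays them ties up O5, which must then be freed again for acylation.
- **Comparison:** the chosen route takes C3 and C5 from the chiral pool, so enantiomeric purity is not at risk, and it faces one diastereoselectivity question instead of an enantioselective step plus a relay sequence.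

**Alternative 3:** The C1–C2 bond is cut in a [3,3] sense. The silyl ketene acetal of the trans‑5‑silyloxy‑6‑vinyl δ‑lactone A6 rearranges through a ring‑enforced boat transition state (Ireland–Claisen ring contraction) to the cyclohexene acid A7.

- **For:** a concerted, stereospecific step sets the quaternary C1 with its methoxy group, places the C3=C4 alkene where the cis‑diol is needed, and delivers O5 already differentiated as a silyl ether. On protecting‑group logic it is stronger than the chosen route, which depends on a regioselective acetonide.
- **Against:** A6 has two defining stereocentres and an α‑methoxy group and must be made enantiopure in a sequence at least as long as the pentitol route to 8. The configuration at C1 depends on the assumed boat geometry. After A7, the dihydroxylation needs its own facial control, anti to the allylic silyl ether and next to a quaternary centre. The α‑alkoxy ketene acetal must survive the heating a boat transition state requires.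
- **Comparison:** that makes three selectivity‑determining events against one in the chosen route, where every centre other than C1/C4 is taken from D‑arabinitol.

Key step: step 7

## Route

Step 1
Reactants: 1 D‑arabinitol
Product: 2 1,5‑di‑O‑trityl‑D‑arabinitol
Conditions: TrCl (2.2 equiv), pyridine, DMAP (cat.), rt → 40 °C
Reagents that add atoms: trityl chloride, ClC(c1ccccc1)(c1ccccc1)c1ccccc1
Why: Tritylation (SN1‑type etherification) is selective for the two primary hydroxyls because the trityl cation is too bulky for the secondary ones; no stereocentre is touched.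

Step 2
Reactants: 2 1,5‑di‑O‑trityl‑D‑arabinitol
Product: 3 2,3,4‑tri‑O‑benzyl‑1,5‑di‑O‑trityl‑D‑arabinitol
Conditions: NaH, BnBr, Bu4NI (cat.), DMF, 0 °C → rt
Reagents that add atoms: benzyl bromide, BrCc1ccccc1
Why: Williamson etherification of the three secondary alkoxides; trityl ethers are stable to base and the C–O bonds at the stereocentres are not broken.

Step 3
Reactants: 3 2,3,4‑tri‑O‑benzyl‑1,5‑di‑O‑trityl‑D‑arabinitol
Product: 4 2,3,4‑tri‑O‑benzyl‑D‑arabinitol
Conditions: p‑TsOH·H2O (cat.), MeOH/CH2Cl2, rt
Reagents that add atoms: none
Why: Acid‑catalysed solvolysis of the trityl ethers, the trityl cation being trapped by methanol; benzyl ethers are inert under these conditions.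

Step 4
Reactants: 4 2,3,4‑tri‑O‑benzyl‑D‑arabinitol
Product: 5 2,3,4‑tri‑O‑benzyl‑1,5‑dideoxy‑1,5‑diiodo‑D‑arabinitol
Conditions: PPh3, imidazole, I2, CH2Cl2, 0 °C → rt
Reagents that add atoms: iodine, II
Why: Garegg–Samuelsson (Appel‑type) iodination: the primary alkoxyphosphonium ions are displaced by iodide in an SN2 reaction; keeping the mixture at or below rt should suppress participation of a benzyl ether oxygen (tetrahydrofuran formation), and the secondary centres are not involved.

Step 5
Reactants: 5 2,3,4‑tri‑O‑benzyl‑1,5‑dideoxy‑1,5‑diiodo‑D‑arabinitol; 6 tosylmethyl isocyanide (TosMIC)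
Product: 7 (3R,5R)‑3,4,5‑tris(benzyloxy)‑1‑isocyano‑1‑tosylcyclohexane (both C1 epimers)
Conditions: NaH (2.2 equiv), DMSO/Et2O, rt, slow addition of 5 and 6 (high dilution)
Reagents that add atoms: none
Why: Van Leusen‑type double alkylation of TosMIC: two successive SN2 reactions of the α‑sulfonyl isocyanide carbanion, the second a 6‑exo‑tet ring closure favoured by dilution. The soft, weakly basic carbanion should substitute rather than eliminate at the β‑benzyloxy iodides. The two C1 epimers converge in step 6.

Step 6
Reactants: 7 (3R,5R)‑3,4,5‑tris(benzyloxy)‑1‑isocyano‑1‑tosylcyclohexane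
Product: 8 (3R,5R)‑3,4,5‑tris(benzyloxy)cyclohexanone
Conditions: conc. aq. HCl, Et2O/CH2Cl2, 0 °C → rt, brief; cold aq. NaHCO3 quench
Reagents that add atoms: water, O
Why: Acid hydrolysis of the geminal isocyano sulfone (hydration of the isocyanide to the formamide, loss of sulfinate, hydrolysis of the N‑acyliminium ion) unmasks the ketone. Short contact and a cold bicarbonate quench should keep the β‑benzyloxy ketone from eliminating. C3 and C5 are untouched and C4 is not stereogenic in 8.

Step 7
Reactants: 8 (3R,5R)‑3,4,5‑tris(benzyloxy)cyclohexanone; 9 furan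
Product: 12 2‑[(3R,5R)‑3,4,5‑tris(benzyloxy)‑1‑methoxycyclohexyl]furan, via 2‑lithiofuran 10 (not isolated), via lithium tertiary alkoxide 11 (not isolated)
Conditions: 9 (1.6 equiv), n‑BuLi (1.5 equiv), THF, 0 °C; 8, THF, −78 °C; then MeI (excess), DMPU, −78 °C → rt
Reagents that add atoms: iodomethane, CI
Why: Furan 9 is lithiated at C2 by n‑BuLi to give 10, which undergoes 1,2‑addition to the carbonyl of 8; the tertiary lithium alkoxide 11 is then O‑methylated by SN2 on iodomethane once DMPU has broken up its aggregates, so that the C1–C7 and O1–CH3 bonds are made in one flask. The closest known reaction type is the equatorial addition of aryl‑ and heteroaryllithium reagents to cyclohexanones that carry an axial 3‑substituent, combined with the use of a 2‑furyl group as a latent carboxyl group. No ring is closed. C1 and C4 become stereocentres together: in the favoured chair of 8 the C3 benzyloxy group is axial and those at C4 and C5 are equatorial (the inverted chair would have two axial benzyloxy groups), and the axial C3–O bond shields the axial trajectory at C1. Compound 10 should therefore approach along the equatorial trajectory from the face that carries O5, which leaves O1 axial and cis to O3 and O4 and places the furyl group equatorial and cis to O5; since C3 and C5 are fixed, this one facial choice defines both C1 and C4. The step needs chemoselectivity for addition over α‑deprotonation (an enolate would expel a β‑benzyloxy group) and facial selectivity for equatorial attack; the low basicity and high nucleophilicity of 10 at −78 °C should secure the first and the axial O3 substituent the second. Chelation of lithium between O1 and the syn‑axial O3 in 11 is expected to stabilise the desired adduct but slows the methylation, which is why the dipolar additive and an excess of iodomethane are used.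

Step 8
Reactants: 12 2‑[(3R,5R)‑3,4,5‑tris(benzyloxy)‑1‑methoxycyclohexyl]furan
Product: 13 3,4,5‑tri‑O‑benzyl‑1‑O‑methyl‑(−)‑quinic acid
Conditions: O3, CH2Cl2/MeOH, −78 °C (Sudan Red 7B end‑point); Me2S, −78 °C → rt; aq. work‑up
Reagents that add atoms: ozone, [O-][O+]=O
Why: Ozonolysis of both furan double bonds leaves C7 as a mixed formic anhydride that collapses to the carboxylic acid (furan as carboxyl surrogate). The electron‑rich furan should be consumed far faster than the benzyl ethers, and the dye end‑point stops the ozone supply at that stage. No stereocentre is involved.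

Step 9
Reactants: 13 3,4,5‑tri‑O‑benzyl‑1‑O‑methyl‑(−)‑quinic acid
Product: 14 tert‑butyl 3,4,5‑tri‑O‑benzyl‑1‑O‑methyl‑(−)‑quinate
Conditions: Cl3CC(=NH)OtBu, CH2Cl2/cyclohexane, rt
Reagents that add atoms: tert‑butyl 2,2,2‑trichloroacetimidate, CC(C)(C)OC(=N)C(Cl)(Cl)Cl
Why: The carboxylic acid protonates the imidate and is O‑alkylated by the tert‑butyl cation equivalent, so no attack at the hindered C7 carbonyl is required; ethers are inert.

Step 10
Reactants: 14 tert‑butyl 3,4,5‑tri‑O‑benzyl‑1‑O‑methyl‑(−)‑quinate
Product: 15 tert‑butyl 1‑O‑methyl‑(−)‑quinate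
Conditions: H2 (1 atm), Pd(OH)2/C, EtOAc/EtOH, rt
Reagents that add atoms: none
Why: Catalytic hydrogenolysis of the three benzyl ethers; nothing else in 14 is reducible, and the bulky tert‑butyl ester should not lactonise onto O5 under neutral conditions.

Step 11
Reactants: 15 tert‑butyl 1‑O‑methyl‑(−)‑quinate
Product: 16 tert‑butyl 3,4‑O‑isopropylidene‑1‑O‑methyl‑(−)‑quinate
Conditions: Me2C(OMe)2, PPTS (cat.), acetone, rt; Et3N quench
Reagents that add atoms: 2,2‑dimethoxypropane, COC(C)(C)OC
Why: Thermodynamically controlled transacetalisation: only the cis O3/O4 pair can span an unstrained cis‑fused dioxolane, so O5–H stays free; the weak acid should spare the tert‑butyl ester.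

Step 12
Reactants: 17 caffeic acid
Product: 18 (E)‑3,4‑diacetoxycinnamic acid
Conditions: Ac2O, pyridine, DMAP (cat.), 0 °C → rt; then H2O
Reagents that add atoms: acetic anhydride, CC(=O)OC(C)=O
Why: Acetylation of both phenols; the mixed anhydride formed at the carboxyl group is hydrolysed on aqueous work‑up and the E‑alkene is untouched.

Step 13
Reactants: 18 (E)‑3,4‑diacetoxycinnamic acid
Product: 19 (E)‑3,4‑diacetoxycinnamoyl chloride
Conditions: (COCl)2, DMF (cat.), CH2Cl2, 0 °C → rt
Reagents that add atoms: oxalyl chloride, ClC(=O)C(=O)Cl
Why: Acid chloride formation through the chloroiminium (Vilsmeier‑type) intermediate; aryl acetates and the E‑alkene are unaffected.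

Step 14
Reactants: 16 tert‑butyl 3,4‑O‑isopropylidene‑1‑O‑methyl‑(−)‑quinate; 19 (E)‑3,4‑diacetoxycinnamoyl chloride
Product: 20 tert‑butyl 5‑O‑[(E)‑3,4‑diacetoxycinnamoyl]‑3,4‑O‑isopropylidene‑1‑O‑methyl‑(−)‑quinate
Conditions: pyridine, DMAP (cat.), CH2Cl2, 0 °C → rt
Reagents that add atoms: none
Why: DMAP‑catalysed acylation of the only free, equatorial hydroxyl through the acylpyridinium ion; the C5–O bond is not broken, so the configuration is retained.

Step 15
Reactants: 20 tert‑butyl 5‑O‑[(E)‑3,4‑diacetoxycinnamoyl]‑3,4‑O‑isopropylidene‑1‑O‑methyl‑(−)‑quinate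
Product: 21 target
Conditions: 2 M aq. HCl/THF (1:1), rt, Ar, dark
Reagents that add atoms: none
Why: Acid‑catalysed hydrolysis: the acetonide should go first, followed by the aryl acetates and the tert‑butyl ester (alkyl–oxygen fission), while the conjugated secondary cinnamate ester is expected to hydrolyse much more slowly. Acid avoids the acyl migration and catechol oxidation that base would cause, and no stereocentre is affected.

## Compound list

1 | D‑arabinitol, (2R,4R)‑pentane‑1,2,3,4,5‑pentol | OC[C@@H](O)C(O)[C@H](O)CO | starting material
2 | 1,5‑di‑O‑trityl‑D‑arabinitol | C(c1ccccc1)(c1ccccc1)(c1ccccc1)OC[C@@H](O)C(O)[C@H](O)COC(c1ccccc1)(c1ccccc1)c1ccccc1 | intermediate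
3 | 2,3,4‑tri‑O‑benzyl‑1,5‑di‑O‑trityl‑D‑arabinitol | C(c1ccccc1)(c1ccccc1)(c1ccccc1)OC[C@@H](OCc1ccccc1)C(OCc1ccccc1)[C@H](OCc1ccccc1)COC(c1ccccc1)(c1ccccc1)c1ccccc1 | intermediate
4 | 2,3,4‑tri‑O‑benzyl‑D‑arabinitol, (2R,4R)‑2,3,4‑tris(benzyloxy)pentane‑1,5‑diol | OC[C@@H](OCc1ccccc1)C(OCc1ccccc1)[C@H](OCc1ccccc1)CO | intermediate
5 | 2,3,4‑tri‑O‑benzyl‑1,5‑dideoxy‑1,5‑diiodo‑D‑arabinitol, (2S,4S)‑2,3,4‑tris(benzyloxy)‑1,5‑diiodopentane | IC[C@@H](OCc1ccccc1)C(OCc1ccccc1)[C@H](OCc1ccccc1)CI | intermediate
6 | tosylmethyl isocyanide (TosMIC) | Cc1ccc(cc1)S(=O)(=O)C[N+]#[C-] | starting material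
7 | (3R,5R)‑3,4,5‑tris(benzyloxy)‑1‑isocyano‑1‑tosylcyclohexane, both C1 epimers | [C-]#[N+]C1(S(=O)(=O)c2ccc(C)cc2)C[C@@H](OCc2ccccc2)C(OCc2ccccc2)[C@H](OCc2ccccc2)C1 | intermediate
8 | (3R,5R)‑3,4,5‑tris(benzyloxy)cyclohexanone (O3 and O5 trans, C4 not stereogenic) | O=C1C[C@@H](OCc2ccccc2)C(OCc2ccccc2)[C@H](OCc2ccccc2)C1 | intermediate
9 | furan | c1ccoc1 | starting material
10 | 2‑lithiofuran | [Li]c1ccco1 | intermediate (not isolated)
11 | lithium (3R,5R)‑3,4,5‑tris(benzyloxy)‑1‑(furan‑2‑yl)cyclohexan‑1‑olate, O1 cis to O3 and O4 | [Li]O[C@@]1(c2ccco2)C[C@@H](OCc2ccccc2)[C@@H](OCc2ccccc2)[C@H](OCc2ccccc2)C1 | intermediate (not isolated)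
12 | 2‑[(3R,5R)‑3,4,5‑tris(benzyloxy)‑1‑methoxycyclohexyl]furan, methoxy cis to O3 and O4, furyl cis to O5 | CO[C@@]1(c2ccco2)C[C@@H](OCc2ccccc2)[C@@H](OCc2ccccc2)[C@H](OCc2ccccc2)C1 | intermediate
13 | 3,4,5‑tri‑O‑benzyl‑1‑O‑methyl‑(−)‑quinic acid, (3R,5R)‑3,4,5‑tris(benzyloxy)‑1‑methoxycyclohexane‑1‑carboxylic acid with methoxy cis to O3 and O4 and carboxyl cis to O5 | CO[C@@]1(C(=O)O)C[C@@H](OCc2ccccc2)[C@@H](OCc2ccccc2)[C@H](OCc2ccccc2)C1 | intermediate
14 | tert‑butyl 3,4,5‑tri‑O‑benzyl‑1‑O‑methyl‑(−)‑quinate | CO[C@@]1(C(=O)OC(C)(C)C)C[C@@H](OCc2ccccc2)[C@@H](OCc2ccccc2)[C@H](OCc2ccccc2)C1 | intermediate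
15 | tert‑butyl 1‑O‑methyl‑(−)‑quinate (3,4,5‑triol; O3/O4 cis, O4/O5 trans, methoxy cis to O3) | CO[C@@]1(C(=O)OC(C)(C)C)C[C@@H](O)[C@@H](O)[C@H](O)C1 | intermediate
16 | tert‑butyl 3,4‑O‑isopropylidene‑1‑O‑methyl‑(−)‑quinate (cis‑fused dioxolane on O3/O4, O5–H free) | CO[C@@]1(C(=O)OC(C)(C)C)C[C@H]2OC(C)(C)O[C@H]2[C@H](O)C1 | intermediate
17 | caffeic acid, (E)‑3‑(3,4‑dihydroxyphenyl)prop‑2‑enoic acid | O=C(O)/C=C/c1ccc(O)c(O)c1 | starting material
18 | (E)‑3,4‑diacetoxycinnamic acid (3,4‑di‑O‑acetylcaffeic acid) | O=C(O)/C=C/c1ccc(OC(C)=O)c(OC(C)=O)c1 | intermediate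
19 | (E)‑3,4‑diacetoxycinnamoyl chloride (3,4‑di‑O‑acetylcaffeoyl chloride) | O=C(Cl)/C=C/c1ccc(OC(C)=O)c(OC(C)=O)c1 | intermediate
20 | tert‑butyl 5‑O‑[(E)‑3,4‑diacetoxycinnamoyl]‑3,4‑O‑isopropylidene‑1‑O‑methyl‑(−)‑quinate | CO[C@@]1(C(=O)OC(C)(C)C)C[C@H]2OC(C)(C)O[C@H]2[C@H](OC(=O)/C=C/c2ccc(OC(C)=O)c(OC(C)=O)c2)C1 | intermediate
21 | (1S,3R,4R,5R)‑3‑{[(E)‑3‑(3,4‑dihydroxyphenyl)prop‑2‑enoyl]oxy}‑4,5‑dihydroxy‑1‑methoxycyclohexane‑1‑carboxylic acid | CO[C@@]1(C(=O)O)C[C@@H](O)[C@@H](O)[C@H](OC(=O)/C=C/c2ccc(O)c(O)c2)C1 | target

## Step count and least certain steps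

Total: 15 steps. Longest linear sequence: 13 steps (steps 1–11, 14, 15); steps 12 and 13 are the side branch from caffeic acid 17.

**Step 7 (key step).** Four things may go wrong.
- α‑Deprotonation of 8 in place of addition, followed by expulsion of a β‑benzyloxy group.
- Loss of facial selectivity, if the inverted chair reacts or if lithium bound to O3 delivers the nucleophile along the axial trajectory.
- Incomplete methylation of the hindered, probably chelated alkoxide.
- Acid‑promoted ionisation of the tertiary furfuryl ether during work‑up or chromatography, so buffered work‑up and base‑washed silica are required.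

The fallback sets out from 8 and comes back at 12. Compound 10 is premixed with anhydrous CeCl3 in THF at −78 °C; the less basic organocerium reagent should add without enolisation. The adduct is isolated as the tertiary alcohol (3R,5R)‑3,4,5‑tris(benzyloxy)‑1‑(furan‑2‑yl)cyclohexan‑1‑ol F1, at which stage any minor C1 epimer can be removed by chromatography. F1 is then methylated separately with NaH and MeI in DMF to give 12.

**Step 5.** Intermolecular alkylation may outrun ring closure, and SN2 at the β‑oxygenated primary iodide may be slower than the decay of the TosMIC anion or than E2 elimination. The fallback sets out from 5 and comes back at 8. It uses a thermally robust nucleophile that tolerates forcing conditions. Dimethyl malonate and NaH in DMF at 60 °C give dimethyl (3R,5R)‑3,4,5‑tris(benzyloxy)cyclohexane‑1,1‑dicarboxylate F2. Saponification (LiOH, aq. THF/MeOH, then acid) gives (3R,5R)‑3,4,5‑tris(benzyloxy)cyclohexane‑1,1‑dicarboxylic acid F3. Oxidative bis‑decarboxylation with Pb(OAc)4 in pyridine/benzene, followed by mild aqueous hydrolysis of the geminal diacetate, returns ketone 8.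

**Step 8.** Over‑oxidation may occur: benzylic C–H oxidation of the ethers to benzoates if ozone is overdosed, which would block the later hydrogenolysis. The fallback sets out from 8 and comes back at 13. It replaces the furan by a vinyl group as the carboxyl surrogate, so that no ozone is needed. Vinylmagnesium bromide with CeCl3 in THF at −78 °C gives (3R,5R)‑3,4,5‑tris(benzyloxy)‑1‑vinylcyclohexan‑1‑ol F4, by the same equatorial attack. NaH and MeI in DMF give (3R,5R)‑3,4,5‑tris(benzyloxy)‑1‑methoxy‑1‑vinylcyclohexane F5. Lemieux–Johnson cleavage (OsO4 cat., NaIO4, 2,6‑lutidine, dioxane/H2O) gives (3R,5R)‑3,4,5‑tris(benzyloxy)‑1‑methoxycyclohexane‑1‑carbaldehyde F6. Pinnick oxidation (NaClO2, NaH2PO4, 2‑methylbut‑2‑ene, t‑BuOH/H2O) returns acid 13. None of these reagents attacks benzyl ethers.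

**Step 15.** Cleavage of the tert‑butyl ester or of the aryl acetates may be incomplete within the time in which the caffeoyl ester stays intact, or slow acid‑catalysed migration of the caffeoyl group to O4 may set in on prolonged exposure. The fallback sets out from 16 and comes back at 21. It builds the caffeoyl ester without any phenol protection, so that only acidolysis remains at the end. Meldrum's acid in toluene at 90–100 °C acylates O5 through the acylketene to give the malonate half‑ester tert‑butyl 5‑O‑(carboxyacetyl)‑3,4‑O‑isopropylidene‑1‑O‑methyl‑(−)‑quinate F7. Knoevenagel–Doebner condensation with 3,4‑dihydroxybenzaldehyde (pyridine, piperidine cat., rt → 40 °C) gives, with decarboxylation, the E‑configured 3,4‑O‑isopropylidene derivative of the target's tert‑butyl ester, F8. TFA/CH2Cl2/H2O (0 °C → rt) then removes the acetonide and the tert‑butyl ester to give 21.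

## Further compounds

F1 | step 7 | (3R,5R)‑3,4,5‑tris(benzyloxy)‑1‑(furan‑2‑yl)cyclohexan‑1‑ol, O1 cis to O3 and O4 | O[C@@]1(c2ccco2)C[C@@H](OCc2ccccc2)[C@@H](OCc2ccccc2)[C@H](OCc2ccccc2)C1
F2 | step 5 | dimethyl (3R,5R)‑3,4,5‑tris(benzyloxy)cyclohexane‑1,1‑dicarboxylate | COC(=O)C1(C(=O)OC)C[C@@H](OCc2ccccc2)C(OCc2ccccc2)[C@H](OCc2ccccc2)C1
F3 | step 5 | (3R,5R)‑3,4,5‑tris(benzyloxy)cyclohexane‑1,1‑dicarboxylic acid | OC(=O)C1(C(=O)O)C[C@@H](OCc2ccccc2)C(OCc2ccccc2)[C@H](OCc2ccccc2)C1
F4 | step 8 | (3R,5R)‑3,4,5‑tris(benzyloxy)‑1‑vinylcyclohexan‑1‑ol, O1 cis to O3 and O4 | O[C@@]1(C=C)C[C@@H](OCc2ccccc2)[C@@H](OCc2ccccc2)[C@H](OCc2ccccc2)C1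
F5 | step 8 | (3R,5R)‑3,4,5‑tris(benzyloxy)‑1‑methoxy‑1‑vinylcyclohexane, methoxy cis to O3 and O4 | CO[C@@]1(C=C)C[C@@H](OCc2ccccc2)[C@@H](OCc2ccccc2)[C@H](OCc2ccccc2)C1
F6 | step 8 | (3R,5R)‑3,4,5‑tris(benzyloxy)‑1‑methoxycyclohexane‑1‑carbaldehyde, methoxy cis to O3 and O4 | CO[C@@]1(C=O)C[C@@H](OCc2ccccc2)[C@@H](OCc2ccccc2)[C@H](OCc2ccccc2)C1
F7 | step 15 | tert‑butyl 5‑O‑(carboxyacetyl)‑3,4‑O‑isopropylidene‑1‑O‑methyl‑(−)‑quinate | CO[C@@]1(C(=O)OC(C)(C)C)C[C@H]2OC(C)(C)O[C@H]2[C@H](OC(=O)CC(=O)O)C1
F8 | step 15 | 3,4‑O‑isopropylidene derivative of the target's tert‑butyl ester | CO[C@@]1(C(=O)OC(C)(C)C)C[C@H]2OC(C)(C)O[C@H]2[C@H](OC(=O)/C=C/c2ccc(O)c(O)c2)C1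
A1 | alternative 1 | 3‑hydroxy‑4,5‑O‑isopropylidene‑1‑methylenecyclohexane (O3 cis to O4, trans‑fused 4,5‑acetonide) | C=C1C[C@@H](O)[C@H]2OC(C)(C)O[C@@H]2C1
A2 | alternative 1 | spiro‑epoxide of A1, epoxide oxygen on C1 cis to the C3 hydroxyl | O1C[C@@]12C[C@@H](O)[C@H]3OC(C)(C)O[C@@H]3C2
A3 | alternative 2 | buta‑1,3‑diene | C=CC=C
A4 | alternative 2 | methyl 2‑methoxyacrylate | C=C(OC)C(=O)OC
A5 | alternative 2 | methyl (S)‑1‑methoxycyclohex‑3‑ene‑1‑carboxylate | CO[C@@]1(C(=O)OC)CCC=CC1
A6 | alternative 3 | trans‑5‑(tert‑butyldimethylsilyloxy)‑3‑methoxy‑6‑vinyltetrahydropyran‑2‑one (C3 unspecified) | C=C[C@@H]1OC(=O)C(OC)C[C@H]1O[Si](C)(C)C(C)(C)C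
A7 | alternative 3 | (1S,5R)‑5‑(tert‑butyldimethylsilyloxy)‑1‑methoxycyclohex‑3‑ene‑1‑carboxylic acid | CO[C@@]1(C(=O)O)CC=C[C@H](O[Si](C)(C)C(C)(C)C)C1
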